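**Assumption:** compounds 1, 4 and 6 are catalogue items. Compound 1 is distilled just before use, or released the same day from commercial D‑mannitol diacetonide with NaIO4.

## Retrosynthetic overview
1. The acrylic acid comes from a final Knoevenagel–Doebner reaction on a 5‑formyl group, and the same step frees the phenol.
2. The C3–CH2OH group comes from a C3‑(1,3‑dioxolan‑4‑yl) group by glycol cleavage to the C3 aldehyde and then selective reduction. The dioxolane carbon itself becomes the CH2OH carbon.
3. The dihydrofuran is the only ring formed, since both arenes are bought. C3–C3a and C2–O1 are cut together to give an o‑iodophenol and an E‑styrene, which are joined in one light‑driven aryl‑radical/polar‑crossover annulation.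
4. Stereochemical relay: the dioxolane stereocentre (from D‑mannitol) sets C3, and C3 sets C2 (trans).
5. The E‑styrene comes from cross‑metathesis of a bought acetoxystyrene with the vinyl dioxolane made from glyceraldehyde acetonide.

## Route

**Step 1**
Reactants: 1 (R)‑2,2‑dimethyl‑1,3‑dioxolane‑4‑carbaldehyde; 2 methyltriphenylphosphonium bromide
Product: 3 (4S)‑4‑ethenyl‑2,2‑dimethyl‑1,3‑dioxolane
Conditions: 2, KHMDS, THF, 0 °C; then 1, −78 °C → rt; pentane extraction, careful distillation
Reagents that add atoms: methyltriphenylphosphonium bromide, C[P+](c1ccccc1)(c1ccccc1)c1ccccc1.[Br-] (delivers CH2)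
Why: In this Wittig methylenation the unstabilised ylide adds at low temperature faster than it enolises the α‑alkoxy aldehyde, so the bought stereocentre is carried through unchanged (R→S is only a CIP priority change).

**Step 2**
Reactants: 3 (2 equiv); 4 4‑ethenyl‑2‑methoxyphenyl acetate (4‑acetoxy‑3‑methoxystyrene)
Product: 5 4‑{(E)‑2‑[(4S)‑2,2‑dimethyl‑1,3‑dioxolan‑4‑yl]ethenyl}‑2‑methoxyphenyl acetate
Conditions: Hoveyda–Grubbs II (2 mol %), CH2Cl2, 40 °C, N2 sweep (−C2H4)
Reagents that add atoms: none (both partners are numbered reactants)
Why: In this olefin cross‑metathesis a fast styrene partner and a slow, branched allylic‑ether partner give the cross product selectively as the thermodynamic E‑alkene, and the acetate, acetonide and stereocentre are inert.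

**Step 3 (key step)**
Reactants: 5 (1 equiv); 6 4‑hydroxy‑3‑iodo‑5‑methoxybenzaldehyde (5‑iodovanillin, 2 equiv, added in two portions)
Product: 7 4‑{(2S,3S)‑3‑[(4S)‑2,2‑dimethyl‑1,3‑dioxolan‑4‑yl]‑5‑formyl‑7‑methoxy‑2,3‑dihydro‑1‑benzofuran‑2‑yl}‑2‑methoxyphenyl acetate (2,3‑trans; same spatial arrangement as the target)
Conditions: 10‑phenylphenothiazine (PTH, 5 mol %), 2,6‑lutidine (2 equiv), degassed MeCN (0.1 M), 390 nm LEDs, rt; chromatography to remove the minor C3 diastereomer
Reagents that add atoms: none (both partners are numbered reactants; HI is lost to lutidine)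
Why: Proposed new method: excited PTH (about −2.1 V vs SCE) puts an electron into the formyl‑arene π* of 6, iodide leaves, and the σ‑aryl radical adds to the styrene carbon remote from the arene to give the benzylic radical; PTH•+ (about +0.7 V), or the I2/I3− it makes from iodide, oxidises that radical (about +0.4 V) to the benzylic iodide/cation, and the adjacent phenol closes the five‑membered ring, so the cycle is redox‑neutral; C3 is set in the radical addition, where both the Kishi/Felkin conformer (allylic C–H in the alkene plane, attack anti to C–O) and the inside‑alkoxy conformer of the (S)‑dioxolane expose the same Si face of the attacked carbon (anti adduct, expected dr about 4–8:1, and the minor isomer is a separable diastereomer); C2 is set in the ring closure, trans to the bulky C3 group; E/Z scrambling of 5 under light is harmless because the geometry is erased at the radical stage; the closest known reaction types are photoredox Meerwein oxyarylation of styrenes (diazonium or iodonium radical sources) and oxidative phenol–styrene [3+2] cycloaddition, neither of which has been shown with an o‑iodophenol as the C,O‑donor or with acyclic 1,2‑induction from an allylic stereocentre.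

**Step 4**
Reactants: 7
Product: 8 4‑[(2S,3S)‑3,5‑diformyl‑7‑methoxy‑2,3‑dihydro‑1‑benzofuran‑2‑yl]‑2‑methoxyphenyl acetate
Conditions: H5IO6 (2.2 equiv), EtOAc, 0 °C → rt; filter, cold aq Na2S2O3 then brine wash, dry (Na2SO4); no chromatography, the EtOAc solution is used the same day
Reagents that add atoms: none (the new aldehyde oxygen is the original dioxolane oxygen; acetone and formaldehyde are lost)
Why: Periodic acid performs acetonide hydrolysis and Malaprade glycol cleavage of the terminal dioxolane in one pot, the mildly acidic base‑free medium suppresses enolisation and E1cB ring opening at C3, and the acetate keeps the oxidant off the guaiacyl phenol; no new stereocentre is made, since the bought stereocentre is erased as its carbon becomes CHO.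

**Step 5**
Reactants: 8
Product: 9 4‑[(2S,3R)‑5‑formyl‑3‑(hydroxymethyl)‑7‑methoxy‑2,3‑dihydro‑1‑benzofuran‑2‑yl]‑2‑methoxyphenyl acetate
Conditions: NaBH(OAc)3 (2 equiv), AcOH (2 equiv), EtOAc, 0 °C, followed by TLC; aq NaHCO3 quench, chromatography
Reagents that add atoms: none (the reductant adds only H)
Why: In this chemoselective triacetoxyborohydride reduction the aliphatic aldehyde reacts much faster than the p‑alkoxy‑deactivated aryl aldehyde, the cold acidic medium keeps C3 from enolising, and C2/C3 keep their geometry (3S→3R is only a CIP priority change).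

**Step 6**
Reactants: 9; 10 malonic acid
Product: 11 (E)‑3‑[(2S,3R)‑2‑(4‑hydroxy‑3‑methoxyphenyl)‑3‑(hydroxymethyl)‑7‑methoxy‑2,3‑dihydro‑1‑benzofuran‑5‑yl]prop‑2‑enoic acid (target)
Conditions: 10 (4 equiv), pyridine, piperidine (1.5 equiv), 80 °C; concentrate; 1 M NaOH, rt, 1 h, N2; HCl to pH 2–3, 0 °C
Reagents that add atoms: malonic acid, OC(=O)CC(=O)O (delivers =CH–CO2H; CO2 and H2O are lost)
Why: Knoevenagel–Doebner condensation with decarboxylation gives only the E‑cinnamic acid, piperidine and the hydroxide treatment remove the aryl acetate (and any acyl group that has moved to the primary alcohol), and C2/C3 no longer sit next to any carbonyl, so they are not touched.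

## Compound list
1 | (R)‑2,2‑dimethyl‑1,3‑dioxolane‑4‑carbaldehyde | O=C[C@H]1COC(C)(C)O1 | starting material
2 | methyltriphenylphosphonium bromide | C[P+](c1ccccc1)(c1ccccc1)c1ccccc1.[Br-] | starting material
3 | (4S)‑4‑ethenyl‑2,2‑dimethyl‑1,3‑dioxolane | C=C[C@H]1COC(C)(C)O1 | intermediate
4 | 4‑ethenyl‑2‑methoxyphenyl acetate | C=Cc1ccc(OC(C)=O)c(OC)c1 | starting material
5 | 4‑{(E)‑2‑[(4S)‑2,2‑dimethyl‑1,3‑dioxolan‑4‑yl]ethenyl}‑2‑methoxyphenyl acetate | CC(=O)Oc1ccc(/C=C/[C@H]2COC(C)(C)O2)cc1OC | intermediate
6 | 4‑hydroxy‑3‑iodo‑5‑methoxybenzaldehyde (5‑iodovanillin) | O=Cc1cc(I)c(O)c(OC)c1 | starting material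
7 | 4‑{(2S,3S)‑3‑[(4S)‑2,2‑dimethyl‑1,3‑dioxolan‑4‑yl]‑5‑formyl‑7‑methoxy‑2,3‑dihydro‑1‑benzofuran‑2‑yl}‑2‑methoxyphenyl acetate | COc1cc([C@H]2Oc3c(OC)cc(C=O)cc3[C@@H]2[C@H]4COC(C)(C)O4)ccc1OC(C)=O | intermediate
8 | 4‑[(2S,3S)‑3,5‑diformyl‑7‑methoxy‑2,3‑dihydro‑1‑benzofuran‑2‑yl]‑2‑methoxyphenyl acetate | COc1cc([C@H]2Oc3c(OC)cc(C=O)cc3[C@@H]2C=O)ccc1OC(C)=O | intermediate
9 | 4‑[(2S,3R)‑5‑formyl‑3‑(hydroxymethyl)‑7‑methoxy‑2,3‑dihydro‑1‑benzofuran‑2‑yl]‑2‑methoxyphenyl acetate | COc1cc([C@H]2Oc3c(OC)cc(C=O)cc3[C@@H]2CO)ccc1OC(C)=O | intermediate
10 | malonic acid | OC(=O)CC(=O)O | starting material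
11 | (E)‑3‑[(2S,3R)‑2‑(4‑hydroxy‑3‑methoxyphenyl)‑3‑(hydroxymethyl)‑7‑methoxy‑2,3‑dihydro‑1‑benzofuran‑5‑yl]prop‑2‑enoic acid (CID38356809) | COc1cc([C@H]2Oc3c(OC)cc(/C=C/C(=O)O)cc3[C@@H]2CO)ccc1O | target

## Summary
**Total steps:** 6
**Longest linear sequence:** 6 (1 → 3 → 5 → 7 → 8 → 9 → 11)

**Steps most likely to fail**
1. **Step 3 (the new annulation).**
   - Risks:
     - hydrodeiodination of 6;
     - intramolecular H‑transfer from the phenol to the benzylic radical, giving a hydroarylation by‑product;
     - slow addition to the hindered alkene;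
     - direct excitation of the aryl aldehyde at 390 nm, leading to Paternò–Büchi or HAT side reactions;
     - modest dr.
   - Fallback (known chemistry, different bonds formed): a [4+1] route.
     - Add the aryl Grignard from O‑silyl‑5‑bromovanillin acetal to 1.
     - Unmask the o‑quinone methide whose exocyclic carbon bears the dioxolane.
     - Trap it with the dimethylsulfonium ylide of a protected 4‑hydroxy‑3‑methoxybenzyl unit, a trans‑selective o‑QM/sulfur‑ylide annulation.
     - Release the aryl aldehyde from its acetal and rejoin the route at step 4.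
   - Note: the sense of induction is checked at 9. If it is reversed, the same sequence is run from (S)‑glyceraldehyde acetonide, which is available from L‑ascorbic acid.
2. **Step 4.**
   - Risks: the α‑aryl, β‑aryloxy aldehyde 8 may enolise, ring‑open (which would erode ee) or aromatise to the benzofuran while it sits in the acidic oxidant.
   - Fallback: never let 8 build up.
     - Hydrolyse the acetonide separately (80 % AcOH) to the isolable diol.
     - Cleave the diol with NaIO4 in pH 7 buffered THF/H2O at 0 °C.
     - Add NaBH4 to the same flask so that both aldehydes are reduced as soon as 8 forms.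
     - Re‑oxidise only the benzylic alcohol with MnO2 to reach 9.
3. **Step 5.**
   - Risk: partial reduction of the aryl aldehyde alongside the aliphatic one.
   - Fallback: remove the competition by re‑ordering the route, at the cost of one extra step.
     - Convert the aryl aldehyde of 7 to the (E)‑methyl cinnamate with Ph3P=CHCO2Me, which is neutral, so the acetate survives.
     - Carry out the H5IO6 cleavage.
     - Reduce the only remaining aldehyde with NaBH4 in MeOH at −20 °C.
     - Finish with LiOH, which removes the methyl ester and the aryl acetate together.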